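**Strategy.** The route rests on disconnecting the bond between the bridging CH2 and the single ring carbon of the dimethoxy ring that lies between its free OH and an OMe. The key step exploits that this CH2 sits on the trihydroxy ring between two phenolic OH groups: a benzylic dimethylamine (Mannich base) on that ring expels the amine to give a dearomatized ortho-quinone methide, which the only unsubstituted carbon of the 4-hydroxy-2,6-dimethoxy ketone captures; tautomerization restores both arenes. Both coupling partners are drawn from one intermediate, 2,4,6-trihydroxy-3-methylisobutyrophenone, itself made by acylation of methylphloroglucinol.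

Key step: step 6

Remark: the target contains no stereocentre, no stereogenic double bond and no configurationally stable axis; it is achiral, so no step has to set or preserve configuration.

**Step 1**
Reactants: 1 2-methylbenzene-1,3,5-triol (2,4,6-trihydroxytoluene); 2 2-methylpropanoyl chloride (isobutyryl chloride)
Product: 3 1-(2,4,6-trihydroxy-3-methylphenyl)-2-methylpropan-1-one
Conditions: AlCl3 (4 equiv), PhNO2/CH2Cl2, 0 °C to 45 °C; then ice/1 M HCl
Reagents that add atoms: none
Why: Friedel–Crafts C-acylation; the two unsubstituted ring carbons of 1 are equivalent, so a single regioisomer should form, and the aluminium-chelated aryl ketone is deactivated towards a second acylation.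

**Step 2**
Reactants: 3 1-(2,4,6-trihydroxy-3-methylphenyl)-2-methylpropan-1-one
Product: 4 1-[4-(benzyloxy)-2,6-dihydroxy-3-methylphenyl]-2-methylpropan-1-one
Conditions: BnBr (1.0 equiv), K2CO3 (1.1 equiv), acetone, rt
Reagents that add atoms: benzyl bromide, BrCc1ccccc1
Why: Williamson etherification under substrate control; with one equivalent of weak base the most acidic hydroxyl, para to the ketone and outside the carbonyl hydrogen bond, should be benzylated in preference to the two ortho hydroxyls.

**Step 3**
Reactants: 4 1-[4-(benzyloxy)-2,6-dihydroxy-3-methylphenyl]-2-methylpropan-1-one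
Product: 5 1-[4-(benzyloxy)-2,6-dimethoxy-3-methylphenyl]-2-methylpropan-1-one
Conditions: Me2SO4 (3 equiv), K2CO3 (4 equiv), acetone, reflux
Reagents that add atoms: dimethyl sulfate, COS(=O)(=O)OC
Why: Exhaustive Williamson O-methylation; the hard electrophile in refluxing acetone should methylate both ortho hydroxyls, the chelated one last, in preference to C-methylation at the free ring carbon.

**Step 4**
Reactants: 5 1-[4-(benzyloxy)-2,6-dimethoxy-3-methylphenyl]-2-methylpropan-1-one
Product: 6 1-(4-hydroxy-2,6-dimethoxy-3-methylphenyl)-2-methylpropan-1-one
Conditions: H2 (1 atm), 10% Pd/C, EtOAc, rt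
Reagents that add atoms: none
Why: Catalytic hydrogenolysis of the benzyl ether; the twisted, di-ortho-substituted aryl ketone and the methyl ethers are not expected to react under these conditions.

**Step 5**
Reactants: 3 1-(2,4,6-trihydroxy-3-methylphenyl)-2-methylpropan-1-one
Product: 7 1-{3-[(dimethylamino)methyl]-2,4,6-trihydroxy-5-methylphenyl}-2-methylpropan-1-one
Conditions: premixed 40% aq. Me2NH (1.5 equiv) and 37% aq. CH2O (1.2 equiv), EtOH, 0 °C to rt
Reagents that add atoms: formaldehyde, C=O; dimethylamine, CNC
Why: Mannich aminomethylation at the only unsubstituted ring carbon of 3; the premixed excess of amine and formaldehyde at low temperature should suppress methylene-bis-arene formation, and the zwitterionic product should precipitate.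

**Step 6**
Reactants: 7 1-{3-[(dimethylamino)methyl]-2,4,6-trihydroxy-5-methylphenyl}-2-methylpropan-1-one; 6 1-(4-hydroxy-2,6-dimethoxy-3-methylphenyl)-2-methylpropan-1-one
Product: 9 1-[4-hydroxy-2,6-dimethoxy-3-methyl-5-[[2,4,6-trihydroxy-3-methyl-5-(2-methylpropanoyl)phenyl]methyl]phenyl]-2-methylpropan-1-one (target), via ortho-quinone methide 8 (not isolated)
Conditions: 6 (2 equiv), degassed 1,4-dioxane, 100 °C, argon sweep; 7 added slowly as a solution
Reagents that add atoms: none
Why: The zwitterionic Mannich base 7 loses dimethylamine (E1cB-type, assisted by either flanking phenol) to give the dearomatized ortho-quinone methide 8, whose exocyclic CH2 is a vinylogous acyl Michael acceptor; the only unsubstituted ring carbon of 6, ortho to its free OH and activated by three oxygens, adds in a conjugate (Friedel–Crafts-type) manner, and two tautomerizations restore both aromatic rings. The closest known reaction type is the ortho-quinone methide benzylation of phenols from phenolic Mannich bases, the standard entry to methylene-bridged bis-acylphloroglucinols. No ring is closed and no stereocentre is created. The step needs cross- over homo-coupling and C- over O-alkylation: 7 has no free ring carbon and so cannot act as the carbon nucleophile, 6 has exactly one and is used in excess while 7 is added slowly, and any aryl benzyl ether formed at oxygen should revert to 8 at 100 °C whereas the C–C adduct is secured by rearomatization. Removal of the volatile amine in the argon stream should drive the sequence forward.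

**Compound list**
1 | 2-methylbenzene-1,3,5-triol (2,4,6-trihydroxytoluene) | Cc1c(O)cc(O)cc1O | starting material
2 | 2-methylpropanoyl chloride (isobutyryl chloride) | CC(C)C(Cl)=O | starting material
3 | 1-(2,4,6-trihydroxy-3-methylphenyl)-2-methylpropan-1-one | CC(C)C(=O)c1c(O)cc(O)c(C)c1O | intermediate
4 | 1-[4-(benzyloxy)-2,6-dihydroxy-3-methylphenyl]-2-methylpropan-1-one | CC(C)C(=O)c1c(O)cc(OCc2ccccc2)c(C)c1O | intermediate
5 | 1-[4-(benzyloxy)-2,6-dimethoxy-3-methylphenyl]-2-methylpropan-1-one | CC(C)C(=O)c1c(OC)cc(OCc2ccccc2)c(C)c1OC | intermediate
6 | 1-(4-hydroxy-2,6-dimethoxy-3-methylphenyl)-2-methylpropan-1-one | CC(C)C(=O)c1c(OC)cc(O)c(C)c1OC | intermediate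
7 | 1-{3-[(dimethylamino)methyl]-2,4,6-trihydroxy-5-methylphenyl}-2-methylpropan-1-one | CN(C)Cc1c(O)c(C)c(O)c(C(=O)C(C)C)c1O | intermediate
8 | 3,5-dihydroxy-2-methyl-6-methylidene-4-(2-methylpropanoyl)cyclohexa-2,4-dien-1-one (ortho-quinone methide) | C=C1C(=O)C(C)=C(O)C(C(=O)C(C)C)=C1O | intermediate (not isolated)
9 | 1-[4-hydroxy-2,6-dimethoxy-3-methyl-5-[[2,4,6-trihydroxy-3-methyl-5-(2-methylpropanoyl)phenyl]methyl]phenyl]-2-methylpropan-1-one (EANPDB:ROSA_00016) | COc1c(C)c(O)c(Cc2c(O)c(C)c(O)c(C(=O)C(C)C)c2O)c(OC)c1C(=O)C(C)C | target

**Step count and risks**
Total steps: 6. Longest linear sequence: 5 (steps 1, 2, 3, 4, 6); step 5 is a one-step branch from the shared intermediate 3.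

Steps most likely to fail, riskiest first:

Step 6. At 100 °C the methylene unit may be transferred between rings by reversible ipso-attack and retro-Mannich processes (scrambling towards the two symmetrical dimers), and alkylation at oxygen may compete. The fallback sets out from 7 (and 6) and comes back at 9. Compound 7 would be quaternized with MeI in acetone at rt to give N,N,N-trimethyl-1-[2,4,6-trihydroxy-3-methyl-5-(2-methylpropanoyl)phenyl]methanaminium iodide F1. This salt would then be added at 0 °C to the preformed sodium phenoxide of 6 (NaOMe, MeOH). The quinone methide 8 is then released by base-triggered loss of trimethylamine at low temperature instead of by thermolysis, and is met at once by the phenoxide of 6.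

Step 2. Site selectivity among the three hydroxyls may be poor, a second benzylation may follow, and the ambident phenoxide may be benzylated at the free ring carbon. The fallback sets out from 3 and comes back at 6. Sulfonylation with TsCl (1.0 equiv), K2CO3, acetone, 0 °C should give 3,5-dihydroxy-2-methyl-4-(2-methylpropanoyl)phenyl 4-methylbenzenesulfonate F2; a hard sulfonyl electrophile can only react at oxygen and should choose the most acidic, non-chelated hydroxyl. Methylation with Me2SO4/K2CO3 in refluxing acetone should give 3,5-dimethoxy-2-methyl-4-(2-methylpropanoyl)phenyl 4-methylbenzenesulfonate F3. Cleavage of the sulfonate with KOH in MeOH/H2O at reflux, then acidification, should give 6.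

Step 5. The Mannich base may lose amine under the reaction conditions and the resulting quinone methide may be captured by unreacted 3 (symmetrical dimer); retro-Mannich cleavage may occur on isolation. The fallback sets out from 3 (and 6) and comes back at 9. Condensation of 3 with paraformaldehyde and sodium 4-methylbenzenesulfinate in aqueous formic acid at rt should give 1-{2,4,6-trihydroxy-3-methyl-5-[(4-methylbenzenesulfonyl)methyl]phenyl}-2-methylpropan-1-one F4; the sulfinate in excess should intercept the transient quinone methide, and the sulfone is stable to acid. Treatment of the sulfone with 6 and K2CO3 in MeCN at 0 °C to rt should expel sulfinate, regenerate 8 and give 9.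

**Further compounds**
F1 | step 6 | N,N,N-trimethyl-1-[2,4,6-trihydroxy-3-methyl-5-(2-methylpropanoyl)phenyl]methanaminium iodide | C[N+](C)(C)Cc1c(O)c(C)c(O)c(C(=O)C(C)C)c1O.[I-]
F2 | step 2 | 3,5-dihydroxy-2-methyl-4-(2-methylpropanoyl)phenyl 4-methylbenzenesulfonate | CC(C)C(=O)c1c(O)cc(OS(=O)(=O)c2ccc(C)cc2)c(C)c1O
F3 | step 2 | 3,5-dimethoxy-2-methyl-4-(2-methylpropanoyl)phenyl 4-methylbenzenesulfonate | CC(C)C(=O)c1c(OC)cc(OS(=O)(=O)c2ccc(C)cc2)c(C)c1OC
F4 | step 5 | 1-{2,4,6-trihydroxy-3-methyl-5-[(4-methylbenzenesulfonyl)methyl]phenyl}-2-methylpropan-1-one | Cc1ccc(S(=O)(=O)Cc2c(O)c(C)c(O)c(C(=O)C(C)C)c2O)cc1
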